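(The numbers of this flask stand for no real mixture; the rest is arithmetic.)

Late in a run a finished ring still stands among whatever activator remains, so I ask how much activator a ring has met by the end of the clock.

| flask | starting material | activator | time |
|---|---|---|---|
| maple | 0.10 M | 0.200 M | 4.0 min |
| birch | 0.10 M | 0.600 M | 4.0 min |
| ash | 0.10 M | 1.80 M | 4.0 min |

    starting material + activator → activated form (k1 = 0.61 M⁻¹ s⁻¹)
    activated form → ring (k2 = 0.032 s⁻¹)
    starting material + activated form → open dimer (k3 = 0.58 M⁻¹ s⁻¹)
    activator → decomposed reagent (k4 = 0.0056 s⁻¹)
    starting material ⇌ dormant form (K5 = 6.1, k5 = 0.019 s⁻¹)
    activator + ring → over-reaction product (k6 = 0.0070 M⁻¹ s⁻¹)

1. which of these there is most of at the end, counted by the starting material in it, maple (starting material / over-reaction product / open dimer / activated form / ring)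
2. which of these there is most of at the end, counted by the starting material in it, birch (starting material / over-reaction product / open dimer / activated form / ring)
3. which of these there is most of at the end, counted by the starting material in it, ash (starting material / over-reaction product / open dimer / activated form / ring)
4. final amount of the leader among these, as a percentage of the starting material charged, in maple
5. final amount of the leader among these, as a percentage of the starting material charged, in birch
6. final amount of the leader among these, as a percentage of the starting material charged, in ash

- a species is counted by the starting material in it: one open dimer counts as two
- run time (maple): 4.0 min

Write c(activator) for the activator concentration. The activated form has a lifetime of 31.2 s by step 2, and starting material has a half-life of 0.095 min by step 1 at the maple charge, shorter than that lifetime. So I let rings appear at that lifetime, and I take one activator per starting material, which leaves a spare charge of c(activator) minus 0.10 M.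

From then on the activator decays with a half-life of 2.1 min by step 4 alone, shorter than the run, so I replace its falling curve by its mean. Over the remaining 3.48 min, that mean is 0.495 of the spare charge. Loss of ring by step 6 is then pseudo-first-order at this mean, and ring's share of ring plus over-reaction product is exp(−dose). The dose is the spare charge times 0.723 M⁻¹, the ring dose per molar: k6 times the mean fraction times the window. Keeping the charge flat instead gives ash 3.02, and that is the error the mean removes.

My small table, flask by flask:

- maple: spare 0.100 M, dose 0.0723, ring share 93.0%
- birch: spare 0.500 M, dose 0.362, ring share 69.7%
- ash: spare 1.70 M, dose 1.23, ring share 29.2%

By this reckoning ring outweighs over-reaction product while the dose stays under 0.693. Reading down the dose column, maple lies far below that mark and birch lies below it too, so I expect more ring than over-reaction product in both. Ash lies above it, so in ash I expect the order to turn. The open dimer stands outside this split and I have not reckoned its amount, so I commit to the split and give no yields.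

The forecast names ring in maple at 55%, ring in birch at 58%, and over-reaction product in ash at 67%. Its ground for ash is that “the large activator excess survives its decay”.

The flask gives ring at 59.2% in maple, ring at 59.9% in birch, and over-reaction product at 64.6% in ash. The forecast's leaders are right, and its amounts are within the tolerance.

In ash at 4.00 min, ring holds 31.4% of ring plus over-reaction product, against the 29.2% from the dose. I carry 0.723 M⁻¹ to a neighbour of birch charged with 2.4 M of activator, the time unchanged. Its spare charge is 2.30 M and its dose 1.66, above the mark, so its ring share comes to 18.9% and over-reaction product should lead. In that neighbour ring stands at 20.2%, a share of 21.1%, and over-reaction product leads with 75.4%.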